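**Plan**
- Enabling feature: C2, the only stereocentre, lies β to the C4 aryl ketone and carries the pyranone oxygen O1. The pyranone ring can therefore be closed through O1–C2 by conjugate addition of a phenol, provided C3 temporarily carries an ester.
- Retrosynthetic cuts, in order: the two O–CH3 caps at C5 and C8; the C3–CO2t-Bu bond; O1–C2 (ring closure); C2=C3 (Knoevenagel to the C18 Z-enal); C3–C4 (Claisen with tert-butyl acetate); C4–C4a (directed ortho-lithiation and carboxylation of MOM-protected 2,5-dimethoxyphenol).
- Forward order: the benzene ring is purchased; C4, then C3, then C2 with its C17 chain are attached; the pyranone ring closes last; decarboxylation and demethylation finish.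
- Stereochemistry: C2 (R) is set in the ring closure by a cinchona-alkaloid thiourea; the Z alkene arrives with the aldehyde; C3 is transient and is erased.

Key step: step 6

Assumption: (Z)-octadec-13-enal, a lepidopteran pheromone component, is taken as a purchasable starting material of high Z purity.
Assumption: the quinine- and quinidine-derived thioureas attack opposite faces; in step 6 whichever pseudoenantiomer delivers the 2R sense with an aliphatic alkylidene is taken.

**Route**

Step 1
Reactants: 1 2,5-dimethoxyphenol
Product: 2 1,4-dimethoxy-2-(methoxymethoxy)benzene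
Conditions: MOMCl, i-Pr2NEt, CH2Cl2, 0 °C → rt
Reagents that add atoms: chloromethyl methyl ether (MOMCl), COCCl
Why: O-Alkylation of the phenoxide with the chloromethyl ether (Williamson-type MOM protection) should be clean for an unhindered phenol and installs the acetal that will direct the lithiation.

Step 2
Reactants: 2 1,4-dimethoxy-2-(methoxymethoxy)benzene
Product: 4 methyl 3,6-dimethoxy-2-(methoxymethoxy)benzoate, via aryllithium 3 (not isolated)
Conditions: n-BuLi, THF, 0 °C; then cannulated into ClCO2Me (excess), THF, −78 °C
Reagents that add atoms: methyl chloroformate, COC(=O)Cl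
Why: Directed ortho-metalation: the ring hydrogen flanked by the OMOM and OMe groups is the most acidic and the lithium is chelated by both oxygens, so n-BuLi should lithiate only there, and inverse addition of the hindered aryllithium to excess chloroformate at −78 °C should stop at the ester.

Step 3
Reactants: 4 methyl 3,6-dimethoxy-2-(methoxymethoxy)benzoate
Product: 5 methyl 2-hydroxy-3,6-dimethoxybenzoate
Conditions: HCl (3 M aq., cat.), MeOH, 50 °C
Reagents that add atoms: none
Why: Acid-catalysed acetal methanolysis removes the MOM group once it has served as director; the methyl ester is unchanged in methanol, the aryl methyl ethers are inert, and no tert-butyl ester is yet present to conflict with the acid.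

Step 4
Reactants: 5 methyl 2-hydroxy-3,6-dimethoxybenzoate; 6 tert-butyl acetate
Product: 8 tert-butyl 3-(2-hydroxy-3,6-dimethoxyphenyl)-3-oxopropanoate, via lithium ester enolate 7 (not isolated)
Conditions: 6, LiN(i-Pr)2 (4 equiv), THF, −78 °C; then 5, −78 °C → rt; aq. NH4Cl
Reagents that add atoms: none
Why: Crossed Claisen condensation: one equivalent of enolate is spent on the phenol, a second adds to the lithium-chelated salicylate carbonyl and a third holds the product as its enolate so that no further addition occurs, while the tert-butyl ester resists attack by the neighbouring phenoxide, so no coumarin should form.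

Step 5
Reactants: 8 tert-butyl 3-(2-hydroxy-3,6-dimethoxyphenyl)-3-oxopropanoate; 9 (Z)-octadec-13-enal
Product: 10 tert-butyl (15Z)-2-(2-hydroxy-3,6-dimethoxybenzoyl)icosa-2,15-dienoate (expected as a mixture of 2E and 2Z isomers)
Conditions: piperidine (0.2 equiv), AcOH (0.2 equiv), 4 Å molecular sieves, toluene, 0 °C → rt; cold dilute acid wash
Reagents that add atoms: none
Why: Knoevenagel condensation through the piperidine-derived iminium ion of the aldehyde and the enol of the β-keto ester, with sieves taking up the water; buffered catalysis at or below room temperature should limit aldehyde self-condensation, double-bond migration and premature ring closure, and the alkylidene geometry does not matter for the next step.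

Step 6
Reactants: 10 tert-butyl (15Z)-2-(2-hydroxy-3,6-dimethoxybenzoyl)icosa-2,15-dienoate
Product: 11 tert-butyl (2R,3R)-2-[(Z)-heptadec-12-enyl]-5,8-dimethoxy-4-oxochromane-3-carboxylate (trans keto form, C3 epimerisable)
Conditions: 1-[3,5-bis(trifluoromethyl)phenyl]-3-(6'-methoxycinchonan-9-yl)thiourea (10 mol %; 9-epi-quinine or 9-epi-quinidine series, pseudoenantiomer chosen for 2R), toluene, −25 °C; cold 1 M HCl wash, crude product carried on
Reagents that add atoms: none
Why: The thiourea N–H pair of the catalyst hydrogen-bonds the ketone/ester 1,3-dicarbonyl of 10 while the quinuclidine nitrogen takes up the proton of the 2-hydroxyl, and the phenol oxygen adds to the alkylidene carbon to form O1–C2, the resulting enolate being protonated at C3 to the more stable trans keto ester. The closest known reaction type is the bifunctional cinchona-thiourea-catalysed intramolecular oxa-Michael addition of phenols to alkylidene β-keto esters that gives flavanones and 2-alkylchromanones. The pyranone ring closes in a 6-endo-trig mode. C2 is set by the catalyst, whose chiral pocket exposes one face of the bound alkylidene to the tethered phenoxide (2R with the pseudoenantiomer chosen), whereas C3 is under thermodynamic control and disappears in step 7. The step needs enantiofacial selectivity and a slow uncatalysed closure: the extra ester supplies the second hydrogen-bond acceptor for two-point binding and enough activation for reaction at −25 °C in toluene, both alkylidene isomers lead to the same ring and can equilibrate through reversible addition, and because the other two ring oxygens are capped as methyl ethers the 2-hydroxyl is the only nucleophile, so only the 5,8-dioxygenated chromanone can form.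

Step 7
Reactants: 11 tert-butyl (2R,3R)-2-[(Z)-heptadec-12-enyl]-5,8-dimethoxy-4-oxochromane-3-carboxylate
Product: 13 (2R)-2-[(Z)-heptadec-12-enyl]-5,8-dimethoxychroman-4-one, via β-keto acid 12 (not isolated)
Conditions: TsOH·H2O (1 equiv), toluene, 80 °C
Reagents that add atoms: none
Why: Acid-catalysed loss of isobutene from the tert-butyl ester (E1) and thermal decarboxylation of the β-keto acid through its cyclic six-membered transition state remove the auxiliary ester and the C3 stereocentre; C2 is untouched because acid generates neither the phenoxide nor the enolate needed to reopen the ring, and the isolated Z alkene and methyl ethers should tolerate TsOH at this temperature.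

Step 8
Reactants: 13 (2R)-2-[(Z)-heptadec-12-enyl]-5,8-dimethoxychroman-4-one
Product: 14 (2R)-2-[(Z)-heptadec-12-enyl]-5,8-dihydroxychroman-4-one
Conditions: BBr3 (4 equiv), CH2Cl2, −78 → 0 °C; ice-water quench
Reagents that add atoms: none
Why: Lewis-acid ether cleavage with BBr3: bromide attacks the methyl carbons of the boron-complexed ethers (SN2) far faster than the secondary C2 of the ring ether, the C5 ether being further assisted by chelation to the C4 carbonyl, and the low temperature with a cold aqueous quench should spare the Z alkene and the C2 stereocentre.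

**Compound list**
1 | 2,5-dimethoxyphenol | COc1ccc(OC)c(O)c1 | starting material
2 | 1,4-dimethoxy-2-(methoxymethoxy)benzene | COCOc1cc(OC)ccc1OC | intermediate
3 | [3,6-dimethoxy-2-(methoxymethoxy)phenyl]lithium (formed in step 2, not isolated) | [Li]c1c(OCOC)c(OC)ccc1OC | intermediate
4 | methyl 3,6-dimethoxy-2-(methoxymethoxy)benzoate | COCOc1c(OC)ccc(OC)c1C(=O)OC | intermediate
5 | methyl 2-hydroxy-3,6-dimethoxybenzoate | COC(=O)c1c(O)c(OC)ccc1OC | intermediate
6 | tert-butyl acetate | CC(=O)OC(C)(C)C | starting material
7 | lithium 1-tert-butoxyethenolate, the lithium enolate of tert-butyl acetate (formed in step 4, not isolated) | [Li]OC(=C)OC(C)(C)C | intermediate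
8 | tert-butyl 3-(2-hydroxy-3,6-dimethoxyphenyl)-3-oxopropanoate | CC(C)(C)OC(=O)CC(=O)c1c(O)c(OC)ccc1OC | intermediate
9 | (Z)-octadec-13-enal | CCCC/C=C\CCCCCCCCCCCC=O | starting material
10 | tert-butyl (15Z)-2-(2-hydroxy-3,6-dimethoxybenzoyl)icosa-2,15-dienoate (2E/2Z mixture) | CCCC/C=C\CCCCCCCCCCCC=C(C(=O)OC(C)(C)C)C(=O)c1c(O)c(OC)ccc1OC | intermediate
11 | tert-butyl (2R,3R)-2-[(Z)-heptadec-12-enyl]-5,8-dimethoxy-4-oxochromane-3-carboxylate (trans) | CCCC/C=C\CCCCCCCCCCC[C@@H]1[C@@H](C(=O)OC(C)(C)C)C(=O)c2c(OC)ccc(OC)c2O1 | intermediate
12 | (2R,3R)-2-[(Z)-heptadec-12-enyl]-5,8-dimethoxy-4-oxochromane-3-carboxylic acid (formed in step 7, not isolated) | CCCC/C=C\CCCCCCCCCCC[C@@H]1[C@@H](C(=O)O)C(=O)c2c(OC)ccc(OC)c2O1 | intermediate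
13 | (2R)-2-[(Z)-heptadec-12-enyl]-5,8-dimethoxychroman-4-one | CCCC/C=C\CCCCCCCCCCC[C@@H]1CC(=O)c2c(OC)ccc(OC)c2O1 | intermediate
14 | (2R)-2-[(Z)-heptadec-12-enyl]-5,8-dihydroxychroman-4-one | CCCC/C=C\CCCCCCCCCCC[C@@H]1CC(=O)c2c(O)ccc(O)c2O1 | target

**Step count**
Total steps: 8. Longest linear sequence: 8 steps (1 → 14); tert-butyl acetate and the aldehyde enter as purchased compounds.

**Steps most likely to fail**

Step 6. What may go wrong: facial selectivity that is too low for an aliphatic alkylidene, erosion by the uncatalysed closure or by ring reopening before the catalyst is removed, and γ-deprotonation that moves the double bond out of conjugation. The enantiomeric purity would be assayed at 13 on a chiral stationary phase. Fallback (the stereocentre is made before the ring and closed with inversion), setting out from aldehyde 9 and returning at 13: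
- Roskamp homologation of 9 with ethyl diazoacetate and SnCl2 in CH2Cl2 would give ethyl (15Z)-3-oxoicos-15-enoate F1.
- Noyori-type hydrogenation of the keto group with RuCl2[(S)-BINAP] in ethanol, under a few atmospheres of H2 with a trace of HCl, would give ethyl (3S,15Z)-3-hydroxyicos-15-enoate F2. Under these conditions the chelating keto ester is normally reduced much faster than a remote 1,2-disubstituted alkene.
- MeNH(OMe)·HCl and i-PrMgCl in THF would convert F2 into (3S,15Z)-3-hydroxy-N-methoxy-N-methylicos-15-enamide F3.
- After deprotonation of the hydroxyl with i-PrMgCl, addition of aryllithium 3 (made from 2 as in step 2) would give (3S,15Z)-1-[3,6-dimethoxy-2-(methoxymethoxy)phenyl]-3-hydroxyicos-15-en-1-one F4.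
- Brief treatment with catalytic HCl in methanol would remove the MOM group to give (3S,15Z)-3-hydroxy-1-(2-hydroxy-3,6-dimethoxyphenyl)icos-15-en-1-one F5.
- Mitsunobu ring closure (PPh3, DIAD, THF, 0 °C) would form O1–C2 with inversion of the S carbinol and give 13.

Step 5. What may go wrong: closure of the free phenol onto the new alkylidene under the amine catalyst (racemic ring closure before the key step), migration of the double bond out of conjugation, and Michael addition of a second molecule of 8. Fallback (the nucleophile is masked during the condensation), setting out from 8 and returning at 10: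
- TBSCl and imidazole in DMF would give tert-butyl 3-[2-(tert-butyldimethylsilyloxy)-3,6-dimethoxyphenyl]-3-oxopropanoate F6.
- Knoevenagel condensation with 9 under the same piperidinium acetate conditions would give tert-butyl (15Z)-2-[2-(tert-butyldimethylsilyloxy)-3,6-dimethoxybenzoyl]icosa-2,15-dienoate F7, which cannot cyclise.
- HF·pyridine in THF at 0 °C, an acidic desilylation that never generates free phenoxide, would release 10.

Step 8. What may go wrong: addition of HBr to the Z alkene or its isomerisation, and Lewis-acid opening of the O1–C2 bond with loss of the stereocentre. Fallback (oxidative instead of Lewis-acidic unmasking of the hydroquinone), setting out from 13 and returning at 14: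
- (NH4)2Ce(NO3)6 in MeCN/H2O at 0 °C would oxidise the para-dimethoxyarene to (2R)-2-[(Z)-heptadec-12-enyl]-2,3-dihydrochromene-4,5,8-trione F8, both methyl groups leaving as methanol.
- Immediate reduction with aqueous Na2S2O4 in a two-phase mixture with ethyl acetate would give 14.

**Further compounds**
F1 | step 6 | ethyl (15Z)-3-oxoicos-15-enoate | CCCC/C=C\CCCCCCCCCCCC(=O)CC(=O)OCC
F2 | step 6 | ethyl (3S,15Z)-3-hydroxyicos-15-enoate | CCCC/C=C\CCCCCCCCCCC[C@H](O)CC(=O)OCC
F3 | step 6 | (3S,15Z)-3-hydroxy-N-methoxy-N-methylicos-15-enamide | CCCC/C=C\CCCCCCCCCCC[C@H](O)CC(=O)N(C)OC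
F4 | step 6 | (3S,15Z)-1-[3,6-dimethoxy-2-(methoxymethoxy)phenyl]-3-hydroxyicos-15-en-1-one | CCCC/C=C\CCCCCCCCCCC[C@H](O)CC(=O)c1c(OCOC)c(OC)ccc1OC
F5 | step 6 | (3S,15Z)-3-hydroxy-1-(2-hydroxy-3,6-dimethoxyphenyl)icos-15-en-1-one | CCCC/C=C\CCCCCCCCCCC[C@H](O)CC(=O)c1c(O)c(OC)ccc1OC
F6 | step 5 | tert-butyl 3-[2-(tert-butyldimethylsilyloxy)-3,6-dimethoxyphenyl]-3-oxopropanoate | CC(C)(C)OC(=O)CC(=O)c1c(O[Si](C)(C)C(C)(C)C)c(OC)ccc1OC
F7 | step 5 | tert-butyl (15Z)-2-[2-(tert-butyldimethylsilyloxy)-3,6-dimethoxybenzoyl]icosa-2,15-dienoate (2E/2Z mixture) | CCCC/C=C\CCCCCCCCCCCC=C(C(=O)OC(C)(C)C)C(=O)c1c(O[Si](C)(C)C(C)(C)C)c(OC)ccc1OC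
F8 | step 8 | (2R)-2-[(Z)-heptadec-12-enyl]-2,3-dihydrochromene-4,5,8-trione | CCCC/C=C\CCCCCCCCCCC[C@@H]1CC(=O)C2=C(O1)C(=O)C=CC2=O
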